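The readings are calculated with made-up constants; scatter was added.

**The unit.** Per minute is the unit I carry through this flask: how fast the starting material keeps falling late in a run, when the early burst is over.

| flask | starting material | coupling partner | free catalyst | product | time |
|---|---|---|---|---|---|
| amber | 1.00 M | 1.20 M | 0.0500 M |  |  |
| ochre | 0.600 M | 0.800 M | 0.0500 M |  |  |
| grey | 1.00 M | 1.20 M | 0.0500 M | 0.500 M |  |
| blue | 1.00 M | 0.400 M | 0.150 M |  | 30 min |

| run | time / min | [starting material] / M |
|---|---|---|
| amber run | 6.0 | 0.634 |
| amber run | 12 | 0.422 |
| amber run | 18 | 0.309 |
| amber run | 24 | 0.239 |
| amber run | 30 | 0.149 |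
| ochre run | 6.0 | 0.377 |
| ochre run | 12 | 0.250 |
| ochre run | 18 | 0.180 |
| ochre run | 24 | 0.131 |
| ochre run | 30 | 0.079 |
| grey run | 6.0 | 0.643 |
| grey run | 12 | 0.424 |
| grey run | 18 | 0.302 |
| grey run | 24 | 0.213 |
| grey run | 30 | 0.166 |

(each reading ± 0.01 M)

- starting material in the blue run at 30 min, as a share of the starting material charged

- Overall: starting material + coupling partner -> product, with free catalyst as catalyst.
- Constant volume, constant temperature.

**What matters.** At 30 min the amber run keeps 14.9% of its charge of starting material and the ochre run 13.2%, though ochre was charged with less of both reactants . A single ochre reading scatters by 1.67% of the charge, so these two charges barely show in the share. Adding 0.500 M of product, the grey run keeps 16.6%, again close to amber. Free catalyst is 0.0500 M in all three runs, so they cannot show what the 3.00-fold ratio in the blue run does. The late constant matters most: it sits in an exponent, so a relative error in it returns about 1.74 times larger in the share.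

**The number.** I add the amber, ochre and grey readings at each time. The natural log of the sum at 18 min over the sum at 30 min, divided by the time between, gives 0.0581 min⁻¹, my late decay constant. In the blue run the coupling partner is the limiting reagent. I assume, untested, that the decay continues regardless, which leaves 17.5%. I commit to that figure, expecting the extra catalyst to lower it somewhat.

**The result.** The forecast says 46.5%, holding that “the coupling partner is limiting”. The blue run gives 10.6%.

    free catalyst + starting material → loaded catalyst + by-product (1.266 M⁻¹ min⁻¹)
    loaded catalyst + coupling partner → product + free catalyst (0.6660 M⁻¹ min⁻¹)
    starting material → decomposed substrate (0.04962 min⁻¹)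
    free catalyst → spent catalyst (0.1524 min⁻¹)

**The reason.** The blue run falls this low through the step from starting material to decomposed substrate: with that step it holds 10.6% at 30 min, and the same run without it holds 58.5%. The blue run's 10.6% lies below the 17.5% that my late decay constant of 0.0581 min⁻¹ left. The step from starting material to decomposed substrate needs neither catalyst nor coupling partner, and its constant is 0.0496 min⁻¹.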